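**Retrosynthetic overview**

1. Target 17 is reached by hydrogenolysis of the 4'-benzyl ether of disulfate 16. 16 comes from sulfation of the 3-OH and 7-OH of triol 15, and 15 from flavone 12 by C3 hydroxylation and MOM removal.
2. The strategy rests on C4 of ring C: a lone carbonyl carbon whose only carbon neighbours are C4a of ring A and C3 of the C3=C2–aryl unit. It is excised as carbon monoxide; cutting C4a–C4, C4–C3 and O1–C2 leaves aryl iodide 5, arylacetylene 7 and CO 8.
3. Iodide 5 comes from phloroglucinol (bis-MOM ether, iodination ortho to the free OH, acetylation); alkyne 7 comes from O-benzylvanillin by one-carbon homologation.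
4. Ring order: rings A and B are bought as arenes; ring C is the only ring built, in step 5.
5. Protecting groups: MOM on O5 and O7 (removed by acid before sulfation) and benzyl on O4' (removed last, under neutral conditions that sulfate esters tolerate).

Key step: step 5

Assumption: the sulfate esters of 16 and 17 are written in the neutral hydrogen sulfate form of the target SMILES; in practice they would be handled as potassium salts, and the acid form of 17 released by a brief, cold pass through an acidic ion-exchange resin.

**Route**

Step 1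
Reactants: 1 phloroglucinol; 2 chloromethyl methyl ether
Product: 3 3,5-bis(methoxymethoxy)phenol
Conditions: MOMCl (2.1 equiv), iPr2NEt, CH2Cl2–DMF, 0 °C to rt
Reagents that add atoms: chloromethyl methyl ether (2), COCCl
Why: O-alkylation of a phenol with a chloromethyl ether (MOM protection); the three hydroxyls of the symmetric triol are equivalent, so only the degree of alkylation has to be controlled, and the mono- and tris-ethers should be separable and recyclable.

Step 2
Reactants: 3 3,5-bis(methoxymethoxy)phenol
Product: 4 2-iodo-3,5-bis(methoxymethoxy)phenol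
Conditions: NIS (1.0 equiv), CH2Cl2, −20 to 0 °C, dark
Reagents that add atoms: N-iodosuccinimide, O=C1CCC(=O)N1I
Why: Electrophilic aromatic iodination under acid-free conditions that spare the MOM acetals; the two equivalent positions ortho to the free OH are favoured statistically and sterically over C4, which lies between two MOM ethers, and hydrogen bonding of the phenol to the reagent in CH2Cl2 should further guide iodine ortho, any C4 isomer being separable.

Step 3
Reactants: 4 2-iodo-3,5-bis(methoxymethoxy)phenol
Product: 5 2-iodo-3,5-bis(methoxymethoxy)phenyl acetate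
Conditions: Ac2O, pyridine, DMAP (cat.), CH2Cl2, 0 °C to rt
Reagents that add atoms: acetic anhydride, CC(=O)OC(C)=O
Why: Base-catalysed O-acylation of the phenol; the acetate stops ring A from entering the coupling as an electron-rich phenoxide and is removed by the amine in step 5.

Step 4
Reactants: 6 4-(benzyloxy)-3-methoxybenzaldehyde (O-benzylvanillin)
Product: 7 1-(benzyloxy)-4-ethynyl-2-methoxybenzene
Conditions: dimethyl (1-diazo-2-oxopropyl)phosphonate, K2CO3, MeOH–THF, 0 °C to rt
Reagents that add atoms: dimethyl (1-diazo-2-oxopropyl)phosphonate, COP(=O)(OC)C(=[N+]=[N-])C(C)=O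
Why: Seyferth–Gilbert homologation in the Ohira–Bestmann variant: the diazomethylphosphonate anion released by methanolysis adds to the non-enolisable aldehyde, and Horner–Wadsworth–Emmons-type elimination, loss of N2 and 1,2-hydrogen shift of the alkylidene carbene should give the terminal alkyne.

Step 5
Reactants: 5 2-iodo-3,5-bis(methoxymethoxy)phenyl acetate; 7 1-(benzyloxy)-4-ethynyl-2-methoxybenzene; 8 carbon monoxide
Product: 12 2-[4-(benzyloxy)-3-methoxyphenyl]-5,7-bis(methoxymethoxy)-4H-chromen-4-one, via acetoxy ynone 9 (not isolated), via hydroxy ynone 10 (not isolated), via enaminone 11 (not isolated)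
Conditions: PdCl2(PPh3)2 (5 mol%), thiourea (5 mol%), dppp (5 mol%), Et2NH, DBU, CO (1 atm), 40 °C, copper-free
Reagents that add atoms: carbon monoxide (8), [C-]#[O+]
Why: Zerovalent palladium formed in situ from PdCl2(PPh3)2 inserts into the C–I bond of 5, CO insertion gives the aroylpalladium species, and alkynylation by the amine-deprotonated alkyne 7 followed by reductive elimination forges C4a–C4 and C4–C3 in ynone 9. Diethylamine then removes the acetyl group to give 10 and adds to the triple bond to give enaminone 11. Ring C closes when the phenoxide oxygen attacks the aminated β-carbon in a 6-endo-trig addition–elimination that forms O1–C2 and expels diethylamine (direct 6-endo-dig attack in 10 would give the same flavone). The closest known reaction type is the palladium-catalysed carbonylative annulation of o-iodophenyl acetates with terminal arylacetylenes to flavones, and no stereocentre is created. The step needs carbonylative over direct alkyne coupling and 6-endo over 5-exo (aurone) closure: the first is served by copper-free conditions under CO, where CO insertion into the hindered, di-ortho-oxygenated arylpalladium should outrun alkynylation, and the second by the secondary amine, which makes the β-carbon of 11 the electrophilic site. In the substrate, the acetate keeps ring A from reacting as a phenoxide during oxidative addition and frees the nucleophilic oxygen only once the ynone is in place, while the MOM-capped oxygen on the other side of the acyl carbon cannot cyclise, so only O1 closes the ring.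

Step 6
Reactants: 12 2-[4-(benzyloxy)-3-methoxyphenyl]-5,7-bis(methoxymethoxy)-4H-chromen-4-one
Product: 14 2-[4-(benzyloxy)-3-methoxyphenyl]-3-hydroxy-5,7-bis(methoxymethoxy)-4H-chromen-4-one, via flavone epoxide 13 (not isolated)
Conditions: DMDO (ca. 3 equiv, acetone), CH2Cl2, 0 °C to rt, dark; concentrate; p-TsOH·H2O (cat.), CH2Cl2, 0 °C, short contact
Reagents that add atoms: dimethyldioxirane, CC1(C)OO1
Why: Dioxirane epoxidation of the enol-ether-like C2=C3 bond followed by acid-catalysed epoxide-to-enol isomerisation (opening at C2 to the cation stabilised by O1 and the aryl group, then loss of H3) should give the flavonol; the two stereocentres of racemic 13 are erased in the rearrangement, and any MOM loss here is harmless because step 7 removes both.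

Step 7
Reactants: 14 2-[4-(benzyloxy)-3-methoxyphenyl]-3-hydroxy-5,7-bis(methoxymethoxy)-4H-chromen-4-one
Product: 15 2-[4-(benzyloxy)-3-methoxyphenyl]-3,5,7-trihydroxy-4H-chromen-4-one (4'-O-benzylisorhamnetin)
Conditions: conc. HCl (cat.), MeOH–THF, 50 °C
Reagents that add atoms: none
Why: Acid-catalysed methanolysis of the two MOM acetals; the aryl benzyl ether, the aryl methyl ether and the flavonol core are stable to dilute acid at this temperature.

Step 8
Reactants: 15 4'-O-benzylisorhamnetin
Product: 16 4'-O-benzylisorhamnetin 3,7-bis(hydrogen sulfate)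
Conditions: SO3·pyridine (ca. 6 equiv), pyridine–DMF, 0 °C to rt, HPLC control; K+-form cation-exchange resin; C18 chromatography
Reagents that add atoms: sulfur trioxide–pyridine complex, O=S(=O)([O-])[n+]1ccccc1
Why: O-sulfation with a sulfur trioxide–amine complex: the acidic 7-OH and the enolic 3-OH should react, the 5-OH is held in a strong six-membered hydrogen bond to the C4 carbonyl and is inert under these mild conditions, and O4' is blocked as its benzyl ether.

Step 9
Reactants: 16 4'-O-benzylisorhamnetin 3,7-bis(hydrogen sulfate)
Product: 17 isorhamnetin 3,7-di-O-sulfate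
Conditions: H2 (1 atm), 10% Pd/C, MeOH–H2O, rt, neutral pH; then H+-form cation-exchange resin, 0 °C, lyophilise
Reagents that add atoms: none
Why: Catalytic hydrogenolysis of the aryl benzyl ether; aryl sulfate monoester salts and the flavonol C2=C3 bond are not reduced at 1 atm and room temperature, and keeping the medium neutral until the final cold acid exchange protects the acid-labile 3-sulfate.

**Compound list**

1 | phloroglucinol (benzene-1,3,5-triol) | Oc1cc(O)cc(O)c1 | starting material
2 | chloromethyl methyl ether | COCCl | starting material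
3 | 3,5-bis(methoxymethoxy)phenol | COCOc1cc(O)cc(OCOC)c1 | intermediate
4 | 2-iodo-3,5-bis(methoxymethoxy)phenol | COCOc1cc(O)c(I)c(OCOC)c1 | intermediate
5 | 2-iodo-3,5-bis(methoxymethoxy)phenyl acetate | COCOc1cc(OC(C)=O)c(I)c(OCOC)c1 | intermediate
6 | 4-(benzyloxy)-3-methoxybenzaldehyde (O-benzylvanillin) | COc1cc(C=O)ccc1OCc1ccccc1 | starting material
7 | 1-(benzyloxy)-4-ethynyl-2-methoxybenzene | C#Cc1ccc(OCc2ccccc2)c(OC)c1 | intermediate
8 | carbon monoxide | [C-]#[O+] | starting material
9 | 2-{3-[4-(benzyloxy)-3-methoxyphenyl]prop-2-ynoyl}-3,5-bis(methoxymethoxy)phenyl acetate (acetoxy ynone, not isolated) | COCOc1cc(OC(C)=O)c(C(=O)C#Cc2ccc(OCc3ccccc3)c(OC)c2)c(OCOC)c1 | intermediate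
10 | 3-[4-(benzyloxy)-3-methoxyphenyl]-1-[2-hydroxy-4,6-bis(methoxymethoxy)phenyl]prop-2-yn-1-one (hydroxy ynone, not isolated) | COCOc1cc(O)c(C(=O)C#Cc2ccc(OCc3ccccc3)c(OC)c2)c(OCOC)c1 | intermediate
11 | 3-[4-(benzyloxy)-3-methoxyphenyl]-3-(diethylamino)-1-[2-hydroxy-4,6-bis(methoxymethoxy)phenyl]prop-2-en-1-one (enaminone, alkene geometry not defined, not isolated) | COCOc1cc(O)c(C(=O)C=C(N(CC)CC)c2ccc(OCc3ccccc3)c(OC)c2)c(OCOC)c1 | intermediate
12 | 2-[4-(benzyloxy)-3-methoxyphenyl]-5,7-bis(methoxymethoxy)-4H-chromen-4-one | COCOc1cc(OCOC)c2c(c1)oc(-c1ccc(OCc3ccccc3)c(OC)c1)cc2=O | intermediate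
13 | 2,3-epoxide of 12: 2,3-epoxy-2-[4-(benzyloxy)-3-methoxyphenyl]-5,7-bis(methoxymethoxy)chroman-4-one (racemic, oxirane necessarily cis-fused to ring C, one enantiomer drawn, not isolated) | COCOc1cc(OCOC)c2c(c1)O[C@@]1(c3ccc(OCc4ccccc4)c(OC)c3)O[C@H]1C2=O | intermediate
14 | 2-[4-(benzyloxy)-3-methoxyphenyl]-3-hydroxy-5,7-bis(methoxymethoxy)-4H-chromen-4-one | COCOc1cc(OCOC)c2c(c1)oc(-c1ccc(OCc3ccccc3)c(OC)c1)c(O)c2=O | intermediate
15 | 2-[4-(benzyloxy)-3-methoxyphenyl]-3,5,7-trihydroxy-4H-chromen-4-one (4'-O-benzylisorhamnetin) | COc1cc(-c2oc3cc(O)cc(O)c3c(=O)c2O)ccc1OCc1ccccc1 | intermediate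
16 | 4'-O-benzylisorhamnetin 3,7-bis(hydrogen sulfate) (handled as dipotassium salt) | COc1cc(-c2oc3cc(OS(=O)(=O)O)cc(O)c3c(=O)c2OS(=O)(=O)O)ccc1OCc1ccccc1 | intermediate
17 | isorhamnetin 3,7-di-O-sulfate | COc1cc(-c2oc3cc(OS(=O)(=O)O)cc(O)c3c(=O)c2OS(=O)(=O)O)ccc1O | target

**Step count**

Total steps: 9. Longest linear sequence: 8 steps (steps 1, 2, 3, 5, 6, 7, 8, 9, from phloroglucinol); the alkyne branch is one step (step 4).

**Steps most likely to fail**

1. Step 5. Oxidative addition into the hindered, electron-rich C–I bond may be slow and give way to protodeiodination. The aroylpalladium species may be captured by diethylamine as an amide, direct alkyne coupling may bypass CO, or closure may go 5-exo to the aurone.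
Fallback: the ynone is assembled without palladium, setting out from alkyne 7 and chloromethyl methyl ether 2. Commercial 2,4,6-trihydroxybenzaldehyde (O=Cc1c(O)cc(O)cc1O) would be alkylated with 2 (2 equiv, iPr2NEt, CH2Cl2), the hydrogen-bonded ortho hydroxyl staying free, to give 2-hydroxy-4,6-bis(methoxymethoxy)benzaldehyde F1. The lithium acetylide of 7 (n-BuLi, THF, −78 °C, excess to absorb the phenolic proton) should add to F1 to give the racemic propargylic alcohol 3-[4-(benzyloxy)-3-methoxyphenyl]-1-[2-hydroxy-4,6-bis(methoxymethoxy)phenyl]prop-2-yn-1-ol F2. Oxidation with MnO2 in CH2Cl2 would deliver hydroxy ynone 10, and Et2NH in EtOH should close it through 11 to flavone 12, where the route is rejoined. This path also avoids the iodination of step 2.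

2. Step 8. Sulfation of the hydrogen-bonded 3-OH may stall at the 7-monosulfate, forcing conditions may begin to sulfate the 5-OH, and the enol-type 3-sulfate may hydrolyse while the polar salt is isolated.
Fallback: protected sulfate diesters, setting out from triol 15. Treatment with 2,2,2-trichloroethyl chlorosulfate (ClS(=O)(=O)OCC(Cl)(Cl)Cl), Et3N and DMAP in THF should give the neutral, silica-stable 2-[4-(benzyloxy)-3-methoxyphenyl]-5-hydroxy-4-oxo-4H-chromene-3,7-diyl bis(2,2,2-trichloroethyl) bis(sulfate) F3, with the chelated 5-OH untouched. Reductive removal of both trichloroethyl groups with Zn and HCO2NH4 in MeOH, which leaves the benzyl ether intact, would return disulfate 16.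

3. Step 6. Epoxidation of the electron-poor, peri-oxygenated C2=C3 bond may be slow. The dioxirane may then oxidise the benzylic C–H of the benzyl ether or the MOM acetals, and the acid rearrangement may strip MOM groups unevenly.
Fallback: C3 oxygenation through a C3 anion, setting out from flavone 12. Deprotonation at C3 with LiN(iPr)2 (THF, −78 °C) and trapping with B(OMe)3 should give dimethyl {2-[4-(benzyloxy)-3-methoxyphenyl]-5,7-bis(methoxymethoxy)-4-oxo-4H-chromen-3-yl}boronate F4. Oxidation of the C–B bond with H2O2 and AcOH would return flavonol 14.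

**Further compounds**

F1 | step 5 | 2-hydroxy-4,6-bis(methoxymethoxy)benzaldehyde | COCOc1cc(O)c(C=O)c(OCOC)c1
F2 | step 5 | 3-[4-(benzyloxy)-3-methoxyphenyl]-1-[2-hydroxy-4,6-bis(methoxymethoxy)phenyl]prop-2-yn-1-ol (racemic) | COCOc1cc(O)c(C(O)C#Cc2ccc(OCc3ccccc3)c(OC)c2)c(OCOC)c1
F3 | step 8 | 2-[4-(benzyloxy)-3-methoxyphenyl]-5-hydroxy-4-oxo-4H-chromene-3,7-diyl bis(2,2,2-trichloroethyl) bis(sulfate) | COc1cc(-c2oc3cc(OS(=O)(=O)OCC(Cl)(Cl)Cl)cc(O)c3c(=O)c2OS(=O)(=O)OCC(Cl)(Cl)Cl)ccc1OCc1ccccc1
F4 | step 6 | dimethyl {2-[4-(benzyloxy)-3-methoxyphenyl]-5,7-bis(methoxymethoxy)-4-oxo-4H-chromen-3-yl}boronate | COCOc1cc(OCOC)c2c(c1)oc(-c1ccc(OCc3ccccc3)c(OC)c1)c(B(OC)OC)c2=O
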